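The numbers are those of an exercise; the run is a simulation.

The vessel held solid Z stirred in a solution of J and G, and E reached the solution by dissolving from that solid.

    E.J ⇌ X (K1 = 6.6, k1 = 0.012 h⁻¹)
    Z + E.J → Z.E.J (k2 = 0.27 M⁻¹ h⁻¹)
    E + J → E.J (k3 = 2.4 M⁻¹ h⁻¹)
    J + G → J.G (k4 = 2.5 M⁻¹ h⁻¹)
    Z ⇌ E, rate k5*(cs5 - [E]) while solid is left; crystals form when [E] > cs5 (cs5 = 23 mM, k5 = 0.016 h⁻¹)

Z 0.067 M; J 0.134 M; G 0.0201 M; time 5.0 d

- E.J at 5.0 d, in percent of the Z charged
- concentration of E in solution at 5.0 d, in percent of saturation

- in percentages every species weighs as the Z in it: one Z.E.J counts as two
- as a solid, counted per litre of solution: Z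
- at the start none of Z is in solution
- E means what is dissolved; the solid is not counted in it
- run time (flask): 5.0 d

I treated the capture of E by J as fast, because the half-life of E by that step, 0.090 d, was shorter than the run of 5.0 d. In this quasi-steady state, dissolving balanced capture. E then stood at a fraction of saturation equal to a holding level divided by the sum of that level and the free J. The holding level of J is the dissolution coefficient divided by the capture constant, 6.67 mM.

I then turned the settings one after the other. G came first: it binds J into J.G, and the half-life of J by that step, with G held at its charge, was 0.57 d, shorter than the run. So I took the charge of G off J, which left 0.114 M and put E at 5.53% of saturation. With the other charges held, a larger charge of G, still below that of J, leaves less free J, and the ratio then puts E higher.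

Time came next: each E captured costs one J, and while solid lasted, dissolving into a solution kept empty could deliver 0.0442 M by the end, which is 65.9% of the Z charged. I took that full delivery off J, which left 0.0697 M and put E at 8.73% of saturation.

The charge of Z does not enter the dissolving rate while solid is left, so it does not enter my ratio. For E.J I kept no figure of my own, since E.J passes on to X and Z.E.J as it forms.

The forecast gave 24.5% for E.J and 8.3% of saturation for E, holding that “Dissolution is the bottleneck”.

The flask gave 24.0% for E.J and 8.06% of saturation for E. With the other amounts and the time held, the answer for E.J moved by 5 points at a charge of Z of 0.0593 M or 0.0775 M. With the 0.0744 M of J standing at the end of the flask, the holding level gave 8.22%. In the neighbour flask with 0.080 M of G, J ended at 0.0210 M, the holding level gave 24.1%, and E stood at 21.6% of saturation.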